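Two times tell this flask.

| setting | summer | spring | dawn | flask |
|---|---|---|---|---|
| solid substrate | 5.0 × 10⁻⁴ M | 5.0 × 10⁻⁴ M | 2.5 × 10⁻⁴ M | 5.0 × 10⁻⁴ M |
| reagent | 0.75 mM | 1.1 mM | 1.5 mM | 1.50 mM |
| remark | run made earlier | run made earlier | run made earlier |  |
| time |  |  |  | 2.0 min |

| run | time / s | target / % | solid substrate / % |
|---|---|---|---|
| summer | 10.0 | 3 | 66 |
| summer | 15.0 | 12 | 61 |
| summer | 25.0 | 16 | 52 |
| summer | 40.0 | 26 | 42 |
| summer | 80.0 | 52 | 14 |
| spring | 12.0 | 11 | 62 |
| spring | 25.0 | 24 | 49 |
| spring | 40.0 | 37 | 33 |
| spring | 50.0 | 46 | 25 |
| spring | 60.0 | 56 | 15 |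
| spring | 80.0 | 70 | 2 |
| dawn | 15.0 | 31 | 12 |
| dawn | 30.0 | 64 | 3 |
| dawn | 40.0 | 78 | 0 |
| dawn | 60.0 | 88 | 5 |
| dawn | 80.0 | 97 | 1 |

(each reading ± 2 percentage points)

1. how much target there is at 2.0 min, in percent of the solid substrate charged
2. the change that raises the amount of target at 2.0 min, in percent of the solid substrate charged most ("none" if none brings more than 2 percentage points) (Sunday's / Tuesday's / Saturday's / none)
3. amount of target at 2.0 min, in percent of the solid substrate charged, after Saturday's

- solid, in amounts per volume of the solution: solid substrate
- steps under discussion: solid substrate <-> dissolved substrate; dissolved substrate + reagent -> target; reagent -> side product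
- at the start none of the solid substrate is in solution

- Sunday's: doubling the solubility of the solid substrate, all else as stated
- Tuesday's: doubling the amount of reagent, all else as stated
- Saturday's: doubling the dissolution coefficient of the solid substrate, all else as stated

I add two columns. In the spring run, target and solid substrate together fall short of the charge by

29.0 %

at 50.0 s, and its other readings lie near that within their scatter. I take this as the fraction standing dissolved while solid lasts. Dividing the spring slope of target by this fraction and by the mean reagent gives, as a reading with the scatter of these readings, the capture constant, the rate of capture per dissolved fraction and per unit of reagent: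

33.3 L mol⁻¹ s⁻¹

While solid lasts, I take target in the flask to rise steadily, so the solid should end after

55.5 s

Then I expect the dissolved fraction in the flask to decay exponentially (pseudo-first-order). I take reagent as its charge less one substrate charge, which gives the lifetime

30.0 s

The asked time lies 2.15 lifetimes past the end of the solid, so the fraction uncaptured is

3.38 %

and I expect 96.6 %.

The forecast says 95 % of target at 2.0 min, less than my figure, names Tuesday's as the best change and gives 96.5 % after Saturday's, holding that “Target then forms at a steady rate”.

The flask gives 96.5 %, with Tuesday's ahead at 3.5 percentage points and 97.2 % after Saturday's.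

    solid substrate ⇌ dissolved substrate, rate k1*(cs1 - [dissolved substrate]) while solid is left; crystals form when [dissolved substrate] > cs1 (solubility = 0.180 mM, k = 0.196 s⁻¹)
    dissolved substrate + reagent → target (k = 33.9 L mol⁻¹ s⁻¹)
    reagent → side product (k = 3.65 × 10⁻⁴ s⁻¹)

At 1.00 min the flask holds 0 % solid substrate and 28.1 % dissolved substrate; the lifetime carries this to 3.80 % at 2.0 min, where 3.54 % stands. The flask's amount of target at 2.0 min has moved by 5 points once its reagent is lowered to 1.21 mM. For the neighbour flask with 9.0 × 10⁻⁴ M of reagent, the capture constant gives a solid end at 102 s, a lifetime of 75.0 s and 77.2 % target; that neighbour flask stands at 79.5 %.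

The runs are simulated from invented constants, and the scatter is random.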